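**Plan**

- Numbering (bicyclo[3.2.1]octane): C1 prenyl bridgehead, C5 methyl bridgehead, C6 the CH bearing C(CH3)2OH, C7 the CH2, C8 the bridging C=O. The retrosynthesis cuts C1–C7 and C5–C6, which lifts the two-carbon bridge off the six-membered ring and leaves an aromatic acylphloroglucinol and a five-carbon epoxy iodide.
- Feature that allows this: C1–C8(=O)–C5 is the C–C(O)–C unit between two meta carbons of a phloroglucinol, both nucleophilic (a latent 1,3-bis-enolate). The C6–C(OH) pair is what a carbon nucleophile leaves behind when it opens an epoxide at its secondary carbon.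
- Forward: 2-methylphloroglucinol is C-acylated and then C-prenylated at its last free ring carbon; prenol is epoxidised (Sharpless) and converted into the epoxy iodide; the two halves are joined in the last step.
- In that step the six-membered ring is dearomatised by C-alkylation (C1–C7) and the five-membered ring is closed by strain-releasing epoxide opening (C5–C6), giving the bicyclo[3.2.1]octane and the tertiary alcohol together.
- Stereochemistry: C6 is bought from the catalytic asymmetric epoxidation and inverted on opening. C1 and C5 are tied to it because the short tether bridges one ring face only, with the carbinol group exo; the other alkylation epimer can give only a separable diastereomer, never the enantiomer.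

Key step: step 5

Remark: 9 is one enol tautomer of a 2-acyl-1,3-dione; the tautomers interconvert and are treated as one compound, and the dearomatised intermediate is drawn as its dienol form.

Step 1
Reactants: 1 2-methylbenzene-1,3,5-triol (2-methylphloroglucinol)
Product: 2 1-(2,4,6-trihydroxy-3-methylphenyl)-2-methylpropan-1-one
Conditions: i-PrCOCl (1.1 equiv), AlCl3 (4 equiv), PhNO2, 65 °C; then ice, 1 M HCl
Reagents that add atoms: 2-methylpropanoyl chloride, CC(C)C(Cl)=O
Why: Friedel–Crafts acylation of a very electron-rich arene whose two free ring positions are equivalent, so a single regioisomer should form, and the first acyl group deactivates the ring towards a second acylation.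

Step 2
Reactants: 2 1-(2,4,6-trihydroxy-3-methylphenyl)-2-methylpropan-1-one
Product: 3 1-[2,4,6-trihydroxy-3-methyl-5-(3-methylbut-2-en-1-yl)phenyl]-2-methylpropan-1-one
Conditions: prenyl bromide (1.0 equiv), 10% aq. KOH, 0 °C; then 1 M HCl
Reagents that add atoms: 1-bromo-3-methylbut-2-ene (prenyl bromide), CC(C)=CCBr
Why: C-alkylation of the phenoxide by an allylic bromide in water, where hydrogen bonding to oxygen steers the ambident anion to carbon; the one unsubstituted ring carbon reacts first and rearomatises, and one equivalent of bromide at 0 °C should hold back the second, dearomatising alkylation.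

Step 3
Reactants: 4 3-methylbut-2-en-1-ol (prenol)
Product: 6 [(2R)-3,3-dimethyloxiran-2-yl]methyl 4-methylbenzenesulfonate, via epoxy alcohol 5 (not isolated)
Conditions: Ti(OiPr)4 (5 mol%), D-(−)-diisopropyl tartrate (7 mol%), t-BuOOH (1.5 equiv), 4 Å MS, CH2Cl2, −20 °C; then P(OMe)3; then TsCl, Et3N, DMAP (cat.), −10 to 0 °C
Reagents that add atoms: tert-butyl hydroperoxide, CC(C)(C)OO; 4-methylbenzenesulfonyl chloride, Cc1ccc(cc1)S(Cl)(=O)=O
Why: Sharpless asymmetric epoxidation, in which the D-(−)-tartrate should deliver oxygen to the alkene face that gives the (2R)-epoxy alcohol (the natural L-(+)-tartrate gives 2S), followed by in situ sulfonylation of the primary alcohol so that the small water-soluble epoxy alcohol need not be isolated.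

Step 4
Reactants: 6 [(2R)-3,3-dimethyloxiran-2-yl]methyl 4-methylbenzenesulfonate
Product: 7 (2S)-2-(iodomethyl)-3,3-dimethyloxirane
Conditions: NaI (2 equiv), NaHCO3, acetone, rt, dark
Reagents that add atoms: sodium iodide, [Na+].[I-]
Why: Finkelstein SN2 displacement at the primary carbon exchanges the hard sulfonate for a soft iodide that favours C-alkylation; the stereocenter is not touched, and its descriptor changes from R to S only because CH2I outranks the ring carbon in the priority rules.

Step 5
Reactants: 3 1-[2,4,6-trihydroxy-3-methyl-5-(3-methylbut-2-en-1-yl)phenyl]-2-methylpropan-1-one; 7 (2S)-2-(iodomethyl)-3,3-dimethyloxirane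
Product: 9 (1R,5R,6R)-4-hydroxy-6-(2-hydroxypropan-2-yl)-5-methyl-1-(3-methylbut-2-en-1-yl)-3-(2-methylpropanoyl)bicyclo[3.2.1]oct-3-ene-2,8-dione, via dienone epoxide 8 (not isolated)
Conditions: KOH (4 equiv), 7 (1.5 equiv), THF–H2O (1:1), 0 to 40 °C; then cold 1 M HCl to pH 3
Reagents that add atoms: none
Why: Proposed new method: under aqueous KOH the polyanion of 3 should be C-alkylated at its prenyl-bearing ring carbon by the primary iodide of 7 (dearomatising SN2, as established for allylic bromides on this substrate class) to give dienone 8, whose dianion should then open the epoxide with its methyl-bearing enolate carbon; the closest known reaction types are the alkylative dearomatisation–annulation of acylphloroglucinols with bis-electrophiles (there Michael or π-allyl acceptors) and intramolecular enolate alkylation by an epoxide. The new cyclopentanone ring (C1–C7–C6–C5–C8) closes 5-(enolexo)-exo-tet at the secondary epoxide carbon, the normal site of SN2 opening under basic conditions (attack at the tertiary carbon would be 6-endo), and this one closure creates the bicyclo[3.2.1]octane and frees the tertiary alcohol. C6 is controlled by the (2R)-epoxide carbon, which is inverted in the opening, while C1 and C5 are fixed together because the two-carbon tether can bridge only on the ring face on which it sits: the (6R)-epimer 8 closes with the carbinol group exo (syn to C8), the less hindered orientation, and gives 9. The alkylation itself has no facial bias, so the (6S)-epimer of 8 can lead only to the separable 6-endo diastereomer or to O-cyclised ethers and never to the enantiomer of 9, which limits the throughput to the matched epimer but leaves 9 as enantiopure as 7. The step needs carbon and not oxygen to react twice and the second attack to come from the methyl-bearing carbon: the hydrogen-bonding aqueous medium and the soft iodide favour C-alkylation, and in the dianion of 8 the last-formed, most basic enolate is centred on that carbon, whereas the acyl-bearing carbon is the weakly nucleophilic centre of a triketone anion (the same preference is seen in the known annulations of this substrate class). The competing first alkylation at the methyl-bearing carbon of 3, which would end in a constitutional isomer, is the main uncertainty and is answered by the fallback.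

**Compound list**

1 | 2-methylbenzene-1,3,5-triol (2-methylphloroglucinol) | Cc1c(O)cc(O)cc1O | starting material
2 | 1-(2,4,6-trihydroxy-3-methylphenyl)-2-methylpropan-1-one | CC(C)C(=O)c1c(O)cc(O)c(C)c1O | intermediate
3 | 1-[2,4,6-trihydroxy-3-methyl-5-(3-methylbut-2-en-1-yl)phenyl]-2-methylpropan-1-one | CC(C)C(=O)c1c(O)c(C)c(O)c(CC=C(C)C)c1O | intermediate
4 | 3-methylbut-2-en-1-ol (prenol) | CC(C)=CCO | starting material
5 | [(2R)-3,3-dimethyloxiran-2-yl]methanol | OC[C@H]1OC1(C)C | intermediate
6 | [(2R)-3,3-dimethyloxiran-2-yl]methyl 4-methylbenzenesulfonate | Cc1ccc(cc1)S(=O)(=O)OC[C@H]1OC1(C)C | intermediate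
7 | (2S)-2-(iodomethyl)-3,3-dimethyloxirane | IC[C@H]1OC1(C)C | intermediate
8 | (6R)-6-{[(2R)-3,3-dimethyloxiran-2-yl]methyl}-3,5-dihydroxy-4-methyl-6-(3-methylbut-2-en-1-yl)-2-(2-methylpropanoyl)cyclohexa-2,4-dien-1-one | CC(C)=CC[C@@]1(C[C@H]2OC2(C)C)C(O)=C(C)C(O)=C(C(=O)C(C)C)C1=O | intermediate
9 | (1R,5R,6R)-4-hydroxy-6-(2-hydroxypropan-2-yl)-5-methyl-1-(3-methylbut-2-en-1-yl)-3-(2-methylpropanoyl)bicyclo[3.2.1]oct-3-ene-2,8-dione | CC(C)=CC[C@@]12C[C@@H](C(C)(C)O)[C@@](C)(C1=O)C(O)=C(C(=O)C(C)C)C2=O | target

**Step count and risks**

Total step count: 5. Longest linear sequence: 3 steps (1 → 2 → 5, or 3 → 4 → 5).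

Steps most likely to fail:

1. Step 5 (proposed new method). What may go wrong:
   - the polyanion of 3 attacks through oxygen or through its methyl-bearing carbon instead of the prenyl-bearing carbon;
   - the ring closes through an enolate oxygen instead of carbon;
   - the alkylation shows no facial discrimination, which sends part of the correctly alkylated material into the 6-endo series.

   Fallback with known reaction types, setting out from 3: the two bonds are made by a palladium-catalysed dearomative conjunctive allylic annulation, a reaction type established for acylphloroglucinols. Compound 3 and the commercial C5 bis-electrophile (E)-4-chloro-2-methylbut-2-en-1-yl acetate (CC(=O)OC/C(C)=C/CCl), with Pd(PPh3)4 (5 mol%) and K2CO3 in THF at 0 to 50 °C, should undergo C-allylation at the chloride end. The methyl-bearing enolate carbon should then attack the internal terminus of the π-allyl complex formed from the acetate; O-allylation is reversible under zerovalent palladium, so the C–C closed product collects. This should give the racemic exo-isopropenyl bicycle, that is (1R,5R,6S)-4-hydroxy-5-methyl-1-(3-methylbut-2-en-1-yl)-3-(2-methylpropanoyl)-6-(prop-1-en-2-yl)bicyclo[3.2.1]oct-3-ene-2,8-dione F1 together with its (1S,5S,6R)-enantiomer F2. Oxymercuration–demercuration (Hg(OAc)2, THF–H2O; then NaBH4, NaOH) hydrates a 1,1-disubstituted alkene much faster than the trisubstituted prenyl alkene and should give 9 together with its (1S,5S,6S)-enantiomer F3. Resolution on a chiral stationary phase, or crystallisation of the salt of this acidic triketone with a chiral amine, comes back to the route at 9.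

2. Step 2. What may go wrong: over-alkylation, in which the mono-prenylated phenoxide is alkylated again at a substituted ring carbon (dearomatisation) or at oxygen before 2 is consumed.

   Fallback, setting out from 2: the prenyl group is introduced by an acid-mediated Friedel–Crafts prenylation with 2-methylbut-3-en-2-ol and BF3·OEt2 in 1,4-dioxane at room temperature. This is an electrophilic substitution on the neutral arene; no phenoxide is present, so a dearomatising second alkylation cannot follow. It comes back to the route at 3 and makes no new compound.

3. Step 3. What may go wrong: incomplete enantiofacial selectivity in the epoxidation of this 3,3-disubstituted allylic alcohol, and loss of the small epoxide on work-up; any shortfall would pass on as lower enantiomeric purity of 9.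

   Fallback, setting out from 4: the same epoxidation is run, but the crude epoxy alcohol is acylated in the flask with 4-nitrobenzoyl chloride and Et3N to give the crystalline [(2R)-3,3-dimethyloxiran-2-yl]methyl 4-nitrobenzoate F4, which is recrystallised to enantiopurity. Methanolysis (K2CO3, MeOH, 0 °C) then frees 5, now isolated, and tosylation (TsCl, Et3N, DMAP, CH2Cl2) comes back to the route at 6.

Further compounds
F1 | step 5 | (1R,5R,6S)-4-hydroxy-5-methyl-1-(3-methylbut-2-en-1-yl)-3-(2-methylpropanoyl)-6-(prop-1-en-2-yl)bicyclo[3.2.1]oct-3-ene-2,8-dione | CC(C)=CC[C@@]12C[C@@H](C(C)=C)[C@@](C)(C1=O)C(O)=C(C(=O)C(C)C)C2=O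
F2 | step 5 | (1S,5S,6R)-4-hydroxy-5-methyl-1-(3-methylbut-2-en-1-yl)-3-(2-methylpropanoyl)-6-(prop-1-en-2-yl)bicyclo[3.2.1]oct-3-ene-2,8-dione | CC(C)=CC[C@]12C[C@H](C(C)=C)[C@](C)(C1=O)C(O)=C(C(=O)C(C)C)C2=O
F3 | step 5 | (1S,5S,6S)-4-hydroxy-6-(2-hydroxypropan-2-yl)-5-methyl-1-(3-methylbut-2-en-1-yl)-3-(2-methylpropanoyl)bicyclo[3.2.1]oct-3-ene-2,8-dione | CC(C)=CC[C@]12C[C@H](C(C)(C)O)[C@](C)(C1=O)C(O)=C(C(=O)C(C)C)C2=O
F0 | step 2 | none | none
F4 | step 3 | [(2R)-3,3-dimethyloxiran-2-yl]methyl 4-nitrobenzoate | O=C(OC[C@H]1OC1(C)C)c1ccc(cc1)[N+](=O)[O-]
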